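The lactol ring B is traced back to a carbocycle. Lactone carbon C1 and hemiketal carbon C3 are both attached to O2, so joining them directly gives the C1 ketone and C2 carbinol of a 2-hydroxyindan-1-one. Its C3 carries the future C4 methyl, out of reach of enolisation. Oxidative cleavage of that α-ketol with periodic acid releases an aryl carboxylic acid and a ketone that close to the six-membered hemiketal in the same flask, setting C3 under thermodynamic control. The precursor is the fully assembled indanone already carrying the ring C ester on its primary oxygen, with all three phenols held as benzyl ethers so that hydrogenolysis alone finishes the synthesis.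

Key step: step 18

Remarks on the design
- The target is the (3R,4S)-3-hydroxy-3,4-dihydroisocoumarin: the C4 methyl is trans to the C3 hydroxyl and cis to the acyloxymethyl arm. Ring C is a 2,4-dihydroxy-3,5,6-trimethylbenzoate.
- A 3,5-dimethoxyphenyl building block has no carbon for the C5 methyl of ring A (C4 of the indanone). That methyl is therefore put on the aryl bromide first (steps 1 and 2).
- Commercial methyl 2,4-dihydroxy-3,6-dimethylbenzoate lacks the C5 methyl of ring C. It is added in steps 12 and 13.
- The C8 oxygen is changed from a methyl to a benzyl ether at the simple indanone (steps 7 and 8), where chelation-directed demethylation is routine. No Lewis acid then meets the finished lactol, which could lose water to the isocoumarin and erase C4.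
- The secondary carbinol is reoxidised with IBX, which does not fragment vicinal diols.
- C1 of compounds 15 and 22 is an uncontrolled carbinol centre that is oxidised away. C2 of compounds 13, 14, 15, 22 and 23 is drawn as the expected major epimer and is destroyed in step 18, so either epimer converges.
- Assumption: the sense of induction of the copper hydride catalyst on this ortho-substituted enoate is fixed by a pilot reduction; the route is written with (R)-DTBM-SEGPHOS and the mirror-image ligand is taken if the pilot gives the (S)-ester.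

**Route**

Step 1
Reactants: 1 1-bromo-3,5-dimethoxybenzene
Product: 3 2-bromo-4,6-dimethoxybenzaldehyde, via aryl iminium chloride 2 (not isolated)
Conditions: POCl3, DMF, 0 °C then 90 °C; ice water
Reagents that add atoms: N,N-dimethylformamide, CN(C)C=O; water, O
Why: Vilsmeier–Haack formylation should attack the position next to bromine, para to one methoxy group and ortho to the other, in preference to the more crowded site between the two methoxy groups, and hydrolysis of the iminium salt frees the aldehyde.

Step 2
Reactants: 3 2-bromo-4,6-dimethoxybenzaldehyde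
Product: 4 1-bromo-3,5-dimethoxy-2-methylbenzene
Conditions: Et3SiH, TFA, CH2Cl2, 0 °C to rt
Reagents that add atoms: none
Why: Ionic hydrogenation: the aldehyde, activated by its ortho and para methoxy groups, is protonated and reduced twice by the silane through a stabilised benzylic cation, while the aryl bromide is inert.

Step 3
Reactants: 4 1-bromo-3,5-dimethoxy-2-methylbenzene; 5 ethyl crotonate
Product: 6 ethyl (E)-3-(3,5-dimethoxy-2-methylphenyl)but-2-enoate
Conditions: Pd(P(tBu)3)2 (cat.), Cy2NMe, dioxane, 100 °C
Reagents that add atoms: none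
Why: Mizoroki–Heck arylation at the β-carbon of the crotonate and syn β-hydride elimination should give the trisubstituted (E)-enoate with aryl trans to the ester, the bulky electron-rich phosphine on zerovalent palladium being suited to a hindered, electron-rich aryl bromide.

Step 4
Reactants: 6 ethyl (E)-3-(3,5-dimethoxy-2-methylphenyl)but-2-enoate
Product: 7 ethyl (R)-3-(3,5-dimethoxy-2-methylphenyl)butanoate
Conditions: Cu(OAc)2·H2O (cat.), (R)-DTBM-SEGPHOS (cat.), (EtO)2MeSiH, tBuOH, toluene, 0 °C to rt
Reagents that add atoms: none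
Why: Asymmetric conjugate reduction by a bisphosphine-ligated copper hydride delivers hydride to one face of the β-carbon of the geometrically pure (E)-enoate, which sets the benzylic centre (the future C4) under ligand control, and tBuOH protonates the copper enolate to turn the catalyst over.

Step 5
Reactants: 7 ethyl (R)-3-(3,5-dimethoxy-2-methylphenyl)butanoate
Product: 8 (R)-3-(3,5-dimethoxy-2-methylphenyl)butanoic acid
Conditions: LiOH, THF/MeOH/H2O, rt; then aq HCl
Reagents that add atoms: LiOH, [Li+].[OH-]
Why: Plain saponification, in which the stereocentre is β to the carboxyl group and is not touched by base.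

Step 6
Reactants: 8 (R)-3-(3,5-dimethoxy-2-methylphenyl)butanoic acid
Product: 10 (R)-5,7-dimethoxy-3,4-dimethyl-2,3-dihydro-1H-inden-1-one, via mixed trifluoroacetic anhydride 9 (not isolated)
Conditions: TFAA, TFA, CH2Cl2, 0 °C to rt
Reagents that add atoms: none
Why: Intramolecular Friedel–Crafts acylation through the mixed anhydride can close only at the one free ortho position, which is ortho and para to the two methoxy groups, and the β stereocentre takes no part.

Step 7
Reactants: 10 (R)-5,7-dimethoxy-3,4-dimethyl-2,3-dihydro-1H-inden-1-one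
Product: 11 (R)-7-hydroxy-5-methoxy-3,4-dimethyl-2,3-dihydro-1H-inden-1-one
Conditions: BCl3, CH2Cl2, −78 to 0 °C; H2O
Reagents that add atoms: none
Why: Chelation-directed ether cleavage: BCl3 bridges the ketone and the peri C7 methoxy oxygen in a six-membered chelate and chloride removes only that methyl group, leaving the C5 methyl ether.

Step 8
Reactants: 11 (R)-7-hydroxy-5-methoxy-3,4-dimethyl-2,3-dihydro-1H-inden-1-one
Product: 12 (R)-7-(benzyloxy)-5-methoxy-3,4-dimethyl-2,3-dihydro-1H-inden-1-one
Conditions: BnBr, K2CO3, DMF, 60 °C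
Reagents that add atoms: benzyl bromide, BrCc1ccccc1
Why: Williamson etherification of the phenoxide, under base too weak to affect the non-acidic C3 centre.

Step 9
Reactants: 12 (R)-7-(benzyloxy)-5-methoxy-3,4-dimethyl-2,3-dihydro-1H-inden-1-one
Product: 13 methyl (2R,3R)-7-(benzyloxy)-5-methoxy-3,4-dimethyl-1-oxo-2,3-dihydro-1H-indene-2-carboxylate
Conditions: NaH, (MeO)2CO, THF, reflux; then cold dilute aq HCl
Reagents that add atoms: dimethyl carbonate, COC(=O)OC
Why: Claisen-type C-acylation of the ketone enolate, driven by deprotonation of the β-keto ester formed; C2 equilibrates to the epimer trans to the C3 methyl and is lost again later.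

Step 10
Reactants: 13 methyl (2R,3R)-7-(benzyloxy)-5-methoxy-3,4-dimethyl-1-oxo-2,3-dihydro-1H-indene-2-carboxylate
Product: 14 methyl (2R,3S)-7-(benzyloxy)-2-hydroxy-5-methoxy-3,4-dimethyl-1-oxo-2,3-dihydro-1H-indene-2-carboxylate
Conditions: dimethyldioxirane, acetone, 0 °C
Reagents that add atoms: dimethyldioxirane, CC1(C)OO1
Why: Electrophilic α-hydroxylation of the enol of the β-keto ester by the dioxirane, expected from the face opposite the C3 methyl; the C3 descriptor changes from R to S only because C2 gains priority.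

Step 11
Reactants: 14 methyl (2R,3S)-7-(benzyloxy)-2-hydroxy-5-methoxy-3,4-dimethyl-1-oxo-2,3-dihydro-1H-indene-2-carboxylate
Product: 15 (2S,3S)-7-(benzyloxy)-2-(hydroxymethyl)-5-methoxy-3,4-dimethyl-2,3-dihydro-1H-indene-1,2-diol (both C1 epimers)
Conditions: LiAlH4, THF, 0 °C to rt; H2O, aq NaOH
Reagents that add atoms: none
Why: Hydride reduction of ester and ketone together gives the triol, whose new C1 carbinol configuration is immaterial because it is reoxidised in step 17.

Step 12
Reactants: 16 methyl 2,4-dihydroxy-3,6-dimethylbenzoate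
Product: 17 methyl 5-formyl-2,4-dihydroxy-3,6-dimethylbenzoate
Conditions: Cl2CHOMe, TiCl4, CH2Cl2, 0 °C; aq HCl
Reagents that add atoms: dichloromethyl methyl ether, COC(Cl)Cl; water, O
Why: Rieche formylation at C5, the only free ring position, which is ortho to the C4 hydroxyl and para to the C2 hydroxyl.

Step 13
Reactants: 17 methyl 5-formyl-2,4-dihydroxy-3,6-dimethylbenzoate
Product: 18 methyl 2,4-dihydroxy-3,5,6-trimethylbenzoate
Conditions: H2 (1 atm), Pd/C, AcOH, rt
Reagents that add atoms: none
Why: Hydrogenolysis of an aryl aldehyde flanked by ortho and para hydroxyls runs through the benzylic alcohol to the methyl group.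

Step 14
Reactants: 18 methyl 2,4-dihydroxy-3,5,6-trimethylbenzoate
Product: 19 methyl 2,4-bis(benzyloxy)-3,5,6-trimethylbenzoate
Conditions: BnBr, K2CO3, DMF, 70 °C
Reagents that add atoms: benzyl bromide, BrCc1ccccc1
Why: Double Williamson etherification, with heating to overcome the hydrogen-bonded C2 hydroxyl and the flanked C4 hydroxyl.

Step 15
Reactants: 19 methyl 2,4-bis(benzyloxy)-3,5,6-trimethylbenzoate
Product: 20 2,4-bis(benzyloxy)-3,5,6-trimethylbenzoic acid
Conditions: KOH, DMSO/H2O, 100 °C; then aq HCl
Reagents that add atoms: KOH, [K+].[OH-]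
Why: Forcing saponification of a doubly ortho-substituted benzoate by poorly solvated hydroxide in DMSO, to which aryl benzyl ethers are stable.

Step 16
Reactants: 20 2,4-bis(benzyloxy)-3,5,6-trimethylbenzoic acid; 15 (2S,3S)-7-(benzyloxy)-2-(hydroxymethyl)-5-methoxy-3,4-dimethyl-2,3-dihydro-1H-indene-1,2-diol
Product: 22 [(2S,3S)-7-(benzyloxy)-1,2-dihydroxy-5-methoxy-3,4-dimethyl-2,3-dihydro-1H-inden-2-yl]methyl 2,4-bis(benzyloxy)-3,5,6-trimethylbenzoate (both C1 epimers), via acid chloride 21 (not isolated)
Conditions: 20, (COCl)2, DMF (cat.), CH2Cl2, 0 °C to rt, concentrate; then 15, Et3N, DMAP, CH2Cl2, 0 °C to rt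
Reagents that add atoms: none
Why: DMAP-catalysed acyl transfer from the acid chloride, in which the doubly ortho-substituted acyl donor should select the primary hydroxyl over the crowded secondary benzylic and the tertiary hydroxyls.

Step 17
Reactants: 22 [(2S,3S)-7-(benzyloxy)-1,2-dihydroxy-5-methoxy-3,4-dimethyl-2,3-dihydro-1H-inden-2-yl]methyl 2,4-bis(benzyloxy)-3,5,6-trimethylbenzoate
Product: 23 [(2S,3S)-7-(benzyloxy)-2-hydroxy-5-methoxy-3,4-dimethyl-1-oxo-2,3-dihydro-1H-inden-2-yl]methyl 2,4-bis(benzyloxy)-3,5,6-trimethylbenzoate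
Conditions: IBX, DMSO, rt
Reagents that add atoms: none
Why: IBX oxidation of the secondary benzylic carbinol of either epimer to the ketone, a reagent that converts 1,2-diols to α-ketols without breaking the C1–C2 bond.

Step 18
Reactants: 23 [(2S,3S)-7-(benzyloxy)-2-hydroxy-5-methoxy-3,4-dimethyl-1-oxo-2,3-dihydro-1H-inden-2-yl]methyl 2,4-bis(benzyloxy)-3,5,6-trimethylbenzoate
Product: 25 [(3R,4S)-8-(benzyloxy)-3-hydroxy-6-methoxy-4,5-dimethyl-1-oxo-3,4-dihydro-1H-isochromen-3-yl]methyl 2,4-bis(benzyloxy)-3,5,6-trimethylbenzoate, via open keto acid 24 (not isolated)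
Conditions: H5IO6, THF/H2O, 0 °C to rt; aq Na2S2O3 wash, no basic wash
Reagents that add atoms: water, O
Why: Periodic acid ties the tertiary C2 hydroxyl and the hydrated C1 ketone into a five-membered cyclic periodate, whose fragmentation breaks the C1–C2 bond and leaves an aryl carboxylic acid at the former C1 and a ketone at the former C2 (keto acid 24). The closest known reaction type is the Malaprade-type cleavage of α-hydroxy ketones, 2-hydroxyindan-1-ones included, by periodic acid or Pb(OAc)4 to keto acids. The carboxylic acid oxygen then adds to the new ketone in a 6-exo-trig closure that forms the O2–C3 bond and ring B, helped by the α-acyloxy activation of the ketone and by the two arms being held ortho on a fully substituted arene. C3 is set by ring-chain equilibration next to the fixed C4 centre: the C5 methyl pushes the C4 methyl pseudoaxial, and the hemiketal should settle with its hydroxyl axial (anomeric stabilisation) and trans to that methyl and the acyloxymethyl arm equatorial, which is the (3R,4S) arrangement. C4 cannot epimerise before cleavage because it is β to the indanone carbonyl, and afterwards the medium is cold, acidic and free of base while the ketone is masked as the lactol. The selectivity needed is cleavage of the α-ketol alone, secured by the ester on the primary oxygen, which leaves no vicinal diol, and by ether protection of every phenol against oxidation.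

Step 19
Reactants: 25 [(3R,4S)-8-(benzyloxy)-3-hydroxy-6-methoxy-4,5-dimethyl-1-oxo-3,4-dihydro-1H-isochromen-3-yl]methyl 2,4-bis(benzyloxy)-3,5,6-trimethylbenzoate
Product: 26 [(3R,4S)-3,8-dihydroxy-6-methoxy-4,5-dimethyl-1-oxo-3,4-dihydro-1H-isochromen-3-yl]methyl 2,4-dihydroxy-3,5,6-trimethylbenzoate
Conditions: H2 (1 atm), Pd/C, EtOAc, rt
Reagents that add atoms: none
Why: Neutral hydrogenolysis of the three aryl benzyl ethers, under which the lactol, both esters, the C6 methyl ether and the C4 centre should be unaffected.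

**Compound list**

1 | 1-bromo-3,5-dimethoxybenzene | COc1cc(Br)cc(OC)c1 | starting material
2 | [(2-bromo-4,6-dimethoxyphenyl)methylidene]dimethyliminium chloride | C[N+](C)=Cc1c(Br)cc(OC)cc1OC.[Cl-] | intermediate (not isolated)
3 | 2-bromo-4,6-dimethoxybenzaldehyde | O=Cc1c(Br)cc(OC)cc1OC | intermediate
4 | 1-bromo-3,5-dimethoxy-2-methylbenzene | Cc1c(Br)cc(OC)cc1OC | intermediate
5 | ethyl crotonate, ethyl (E)-but-2-enoate | CCOC(=O)/C=C/C | starting material
6 | ethyl (E)-3-(3,5-dimethoxy-2-methylphenyl)but-2-enoate | CCOC(=O)/C=C(\C)c1cc(OC)cc(OC)c1C | intermediate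
7 | ethyl (R)-3-(3,5-dimethoxy-2-methylphenyl)butanoate | COc1cc(OC)cc(c1C)[C@H](C)CC(=O)OCC | intermediate
8 | (R)-3-(3,5-dimethoxy-2-methylphenyl)butanoic acid | COc1cc(OC)cc(c1C)[C@H](C)CC(=O)O | intermediate
9 | (R)-3-(3,5-dimethoxy-2-methylphenyl)butanoic trifluoroacetic anhydride | COc1cc(OC)cc(c1C)[C@H](C)CC(=O)OC(=O)C(F)(F)F | intermediate (not isolated)
10 | (R)-5,7-dimethoxy-3,4-dimethyl-2,3-dihydro-1H-inden-1-one | COc1cc(OC)c2c(c1C)[C@H](C)CC2=O | intermediate
11 | (R)-7-hydroxy-5-methoxy-3,4-dimethyl-2,3-dihydro-1H-inden-1-one | COc1cc(O)c2c(c1C)[C@H](C)CC2=O | intermediate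
12 | (R)-7-(benzyloxy)-5-methoxy-3,4-dimethyl-2,3-dihydro-1H-inden-1-one | COc1cc(OCc3ccccc3)c2c(c1C)[C@H](C)CC2=O | intermediate
13 | methyl (2R,3R)-7-(benzyloxy)-5-methoxy-3,4-dimethyl-1-oxo-2,3-dihydro-1H-indene-2-carboxylate (keto form; C2 epimerisable) | COc1cc(OCc3ccccc3)c2c(c1C)[C@H](C)[C@@H](C(=O)OC)C2=O | intermediate
14 | methyl (2R,3S)-7-(benzyloxy)-2-hydroxy-5-methoxy-3,4-dimethyl-1-oxo-2,3-dihydro-1H-indene-2-carboxylate | COc1cc(OCc3ccccc3)c2c(c1C)[C@H](C)[C@](O)(C(=O)OC)C2=O | intermediate
15 | (2S,3S)-7-(benzyloxy)-2-(hydroxymethyl)-5-methoxy-3,4-dimethyl-2,3-dihydro-1H-indene-1,2-diol, C1 unassigned (both epimers) | COc1cc(OCc3ccccc3)c2c(c1C)[C@H](C)[C@](O)(CO)C2O | intermediate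
16 | methyl 2,4-dihydroxy-3,6-dimethylbenzoate | COC(=O)c1c(C)cc(O)c(C)c1O | starting material
17 | methyl 5-formyl-2,4-dihydroxy-3,6-dimethylbenzoate | COC(=O)c1c(C)c(C=O)c(O)c(C)c1O | intermediate
18 | methyl 2,4-dihydroxy-3,5,6-trimethylbenzoate | COC(=O)c1c(C)c(C)c(O)c(C)c1O | intermediate
19 | methyl 2,4-bis(benzyloxy)-3,5,6-trimethylbenzoate | COC(=O)c1c(C)c(C)c(OCc2ccccc2)c(C)c1OCc1ccccc1 | intermediate
20 | 2,4-bis(benzyloxy)-3,5,6-trimethylbenzoic acid | OC(=O)c1c(C)c(C)c(OCc2ccccc2)c(C)c1OCc1ccccc1 | intermediate
21 | 2,4-bis(benzyloxy)-3,5,6-trimethylbenzoyl chloride | ClC(=O)c1c(C)c(C)c(OCc2ccccc2)c(C)c1OCc1ccccc1 | intermediate (not isolated)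
22 | [(2S,3S)-7-(benzyloxy)-1,2-dihydroxy-5-methoxy-3,4-dimethyl-2,3-dihydro-1H-inden-2-yl]methyl 2,4-bis(benzyloxy)-3,5,6-trimethylbenzoate, C1 unassigned (both epimers) | COc1cc(OCc3ccccc3)c2c(c1C)[C@H](C)[C@](O)(COC(=O)c1c(C)c(C)c(OCc4ccccc4)c(C)c1OCc1ccccc1)C2O | intermediate
23 | [(2S,3S)-7-(benzyloxy)-2-hydroxy-5-methoxy-3,4-dimethyl-1-oxo-2,3-dihydro-1H-inden-2-yl]methyl 2,4-bis(benzyloxy)-3,5,6-trimethylbenzoate | COc1cc(OCc3ccccc3)c2c(c1C)[C@H](C)[C@](O)(COC(=O)c1c(C)c(C)c(OCc4ccccc4)c(C)c1OCc1ccccc1)C2=O | intermediate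
24 | 2-(benzyloxy)-6-[(2S)-4-{[2,4-bis(benzyloxy)-3,5,6-trimethylbenzoyl]oxy}-3-oxobutan-2-yl]-4-methoxy-5-methylbenzoic acid | COc1cc(OCc3ccccc3)c(C(=O)O)c(c1C)[C@H](C)C(=O)COC(=O)c1c(C)c(C)c(OCc4ccccc4)c(C)c1OCc1ccccc1 | intermediate (not isolated)
25 | [(3R,4S)-8-(benzyloxy)-3-hydroxy-6-methoxy-4,5-dimethyl-1-oxo-3,4-dihydro-1H-isochromen-3-yl]methyl 2,4-bis(benzyloxy)-3,5,6-trimethylbenzoate | COc1cc(OCc3ccccc3)c2c(c1C)[C@H](C)[C@](O)(COC(=O)c1c(C)c(C)c(OCc4ccccc4)c(C)c1OCc1ccccc1)OC2=O | intermediate
26 | [(3R,4S)-3,8-dihydroxy-6-methoxy-4,5-dimethyl-1-oxo-3,4-dihydro-1H-isochromen-3-yl]methyl 2,4-dihydroxy-3,5,6-trimethylbenzoate | COc1cc(O)c2c(c1C)[C@H](C)[C@](O)(COC(=O)c1c(C)c(C)c(O)c(C)c1O)OC2=O | target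

**Step count**

Total step count: 19. Longest linear sequence: 15 steps (steps 1 to 11, then 16 to 19); the ring C acid takes 4 steps (12 to 15).

**Steps most likely to fail**

Step 18. The cleavage may stall because the aryl ketone is deactivated by its ortho and para alkoxy groups and sits in a crowded α-ketol. Longer exposure to the acidic medium could then cause loss of water from the lactol toward the isocoumarin, or enolisation of the open keto acid that erodes C4. The fallback sets out from diol ester 22 and leaves out step 17. The vicinal diol of 22 is cleaved with Pb(OAc)4 in CH2Cl2 at 0 °C, a glycol cleavage that is faster than α-ketol cleavage and needs no aqueous acid. This should give the keto aldehyde 2-(benzyloxy)-6-[(2S)-4-{[2,4-bis(benzyloxy)-3,5,6-trimethylbenzoyl]oxy}-3-oxobutan-2-yl]-4-methoxy-5-methylbenzaldehyde F1. Pinnick oxidation of F1 (NaClO2, NaH2PO4, 2-methylbut-2-ene, tBuOH/H2O) should give keto acid 24, which closes as in the main route, and the fallback comes back at 25.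

Step 16. Acyl transfer from the doubly ortho-substituted acid chloride to a neopentyl-type primary alcohol may be sluggish, and forcing it could bring acylation of the secondary carbinol. The fallback sets out from triol 15 and reverses the polarity of ester formation, so that the hindered acid acts as a nucleophile. Selective sulfonylation of the primary hydroxyl (TsCl, pyridine, 0 °C) should give [(2S,3S)-7-(benzyloxy)-1,2-dihydroxy-5-methoxy-3,4-dimethyl-2,3-dihydro-1H-inden-2-yl]methyl 4-methylbenzenesulfonate F2. K2CO3 in MeOH should close it to the spiro-epoxide (2S,3S)-7-(benzyloxy)-5-methoxy-3,4-dimethyl-1,3-dihydrospiro[indene-2,2'-oxiran]-1-ol F3, with C2 retained. The caesium salt of acid 20 (Cs2CO3, DMF, 70 °C) should open F3 at its CH2 terminus, and the fallback comes back at 22.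

Step 4. The ortho methyl twists the aryl group out of conjugation and crowds the β-carbon, so the reduction may be slow or poorly face-selective. Any (Z)-enoate carried over from step 3 would be reduced to the opposite enantiomer. The fallback sets out from bromide 4 and uses auxiliary control with a predictable sense. Mg in THF converts 4 into (3,5-dimethoxy-2-methylphenyl)magnesium bromide F4. (S)-3-[(E)-But-2-enoyl]-4-phenyloxazolidin-2-one F5 is made from (S)-4-phenyloxazolidin-2-one, nBuLi and crotonoyl chloride. F4 is added to F5 with CuBr·SMe2 in THF at −20 °C. The aryl group should enter anti to the C4 phenyl of the chelated syn-s-cis imide, giving (S)-3-[(R)-3-(3,5-dimethoxy-2-methylphenyl)butanoyl]-4-phenyloxazolidin-2-one F6. LiOH and H2O2 in THF/H2O cleave the auxiliary, and the fallback comes back at acid 8, leaving out steps 3 to 5.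

Further compounds
F1 | step 18 | 2-(benzyloxy)-6-[(2S)-4-{[2,4-bis(benzyloxy)-3,5,6-trimethylbenzoyl]oxy}-3-oxobutan-2-yl]-4-methoxy-5-methylbenzaldehyde | COc1cc(OCc3ccccc3)c(C=O)c(c1C)[C@H](C)C(=O)COC(=O)c1c(C)c(C)c(OCc4ccccc4)c(C)c1OCc1ccccc1
F2 | step 16 | [(2S,3S)-7-(benzyloxy)-1,2-dihydroxy-5-methoxy-3,4-dimethyl-2,3-dihydro-1H-inden-2-yl]methyl 4-methylbenzenesulfonate (both C1 epimers) | COc1cc(OCc3ccccc3)c2c(c1C)[C@H](C)[C@](O)(COS(=O)(=O)c1ccc(C)cc1)C2O
F3 | step 16 | (2S,3S)-7-(benzyloxy)-5-methoxy-3,4-dimethyl-1,3-dihydrospiro[indene-2,2'-oxiran]-1-ol (both C1 epimers) | COc1cc(OCc3ccccc3)c2c(c1C)[C@H](C)[C@]1(CO1)C2O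
F4 | step 4 | (3,5-dimethoxy-2-methylphenyl)magnesium bromide | COc1cc(OC)cc([Mg]Br)c1C
F5 | step 4 | (S)-3-[(E)-but-2-enoyl]-4-phenyloxazolidin-2-one | C/C=C/C(=O)N1[C@@H](c2ccccc2)COC1=O
F6 | step 4 | (S)-3-[(R)-3-(3,5-dimethoxy-2-methylphenyl)butanoyl]-4-phenyloxazolidin-2-one | COc1cc(OC)cc(c1C)[C@H](C)CC(=O)N1[C@@H](c2ccccc2)COC1=O
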